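## Analysis of the target

The target 22 is a trans-fused decalin. Ring A (C1–C5, C10) carries a gem-dimethyl group at C4, ring B (C5–C10) carries a methyl group at C8, and C9 is the ring end of an exocyclic, fully substituted double bond C9=C11 whose outer carbon C11 bears chlorine and a 2′,5′-dihydroxy-3′-methoxyphenyl ring (C1′–C6′). There are three stereocentres: H on C5 is α and the methyl on C10 is β (trans fusion), and the methyl on C8 is β, cis to the C10 methyl and 1,3-diaxial to it across C9. The C9=C11 bond is E, with chlorine on the side of C8 and the arene on the side of the quaternary C10. The methoxyhydroquinone is oxidised by air to the quinone, and the alkenyl chloride rules out late hydrogenation over palladium and dissolving-metal steps. The hard part is C9: it lies between the quaternary C10 and the tertiary C8, so any bond made to C9 or C11 on a finished decalin goes into the most crowded site, and the alkene geometry and the axial C8 methyl must be set together. The strategy rests on the array C8–C9–C11: one reduction back, the enol chloride is the tetrasubstituted aryl enone C8(CH3)=C9–C11(=O)Ar of 16, which is the formal metathesis product of a methyl ketone at C8 and an aryl alkyne C9≡C11 attached to C10, as in 15. Ring B is thus closed intramolecularly at its most hindered bond, and the stereochemical problem shrinks to the adjacent centres C5 and C10 of a monocyclic ring A.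

## Retrosynthetic reasoning

**22 ⇒ 21 ⇒ 20.** Only the two O–H bonds at C2′ and C5′ are changed. The free hydroquinone would not survive Lewis acid, organolithium or low-valent nickel chemistry, so it is carried as the trimethyl ether 20. The para pair of methyl ethers is removed oxidatively to the quinone 21, which leaves the 3′-methoxy group in place, and a mild reduction gives 22.

**20 ⇒ 19 ⇒ 17 ⇒ 16.** The C11–Cl bond is traced to the C11–O bond of the enol triflate 19, exchanged with retention of geometry. 19 comes from the silyl enol ether 17, the trapped product of 1,4-hydride addition to the enone 16. This one event must deliver hydrogen to C8 from the α face (giving the 8β-methyl group) and, by reacting through the s-cis enone, place the oxygen (later chlorine) on the side of C8.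

**16 ⇒ 15 (key disconnection).** The C8=C9 bond is cut so that C8 becomes a methyl ketone and C9–C11 an aryl alkyne on C10. This is the place to cut because the bond is the most hindered one of ring B and it is formed here intramolecularly, with C9, C11 and the arene already joined. The forward reaction has to bond C8 to C9 (not C11) and transfer the oxygen to C11. The C1=C2 double bond that the route to ring A leaves behind is only a spectator, so it is hydrogenated beforehand and 15 and 16 are saturated in ring A. This avoids a competing carbonyl–ene reaction and a later diimide step.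

**15 ⇒ 14 ⇒ 13 + 4.** The C11–C1′ bond is cut (Sonogashira coupling), which makes the route convergent. The C8 ketone is masked as a dioxolane in 14 and freed just before the key step.

**13 ⇒ 12 ⇒ 11 ⇒ 10.** C11 is removed: the terminal alkyne 13 is the one-carbon homologue of the non-enolisable aldehyde 12, which comes from the neopentyl alcohol 11. 11 is the hydrogenation product of 10, in which both spectator alkenes (C1=C2 and C6=C7) are saturated at once.

**10 ⇒ 9 ⇒ 8.** The C10–C9 bond is cut by a [2,3]-sigmatropic (Wittig–Still) transform. The quaternary centre C10 is thereby traced to the C2 carbinol of 8: the carbon is delivered to the face that held the oxygen, so the trans alcohol 8 gives the C10 configuration needed. A direct copper-mediated SN2′ transfer of an alkynyl group to C10 would save steps, but alkynyl groups leave copper reluctantly and C10 is neopentyl. The sigmatropic route was preferred because every step is routine.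

**8 ⇒ 7 ⇒ 6 ⇒ 5.** The C2 oxygen is removed (allylic oxidation, then reduction), which leads to the ketal 6 of (S)-α-ionone 5. 5 supplies ring A with the gem-dimethyl group, the C10 methyl, the C5 stereocentre, and the chain C6–C8 with its methyl group.

**4 ⇒ 3 ⇒ 1.** The arene 4 comes from 5-iodovanillin 1 by Dakin oxidation to 3 and O-methylation.

## Alternatives that were turned down

**Alternative 1:** The disconnection cuts C8–C9 and C5–C10 at once and opens both rings to the acyclic triene A1, an (E,E)-diene (C5=C6–C7=C8) tied through C4–C1 to an axially chiral aryl chloroallene (C10=C9=C11). Forward, heating A1 would add the diene across the inner allene bond C9=C10 (intramolecular Diels–Alder) and give A2, the trimethyl ether of the target with an extra C6=C7 double bond.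
- For it: one step makes two C–C bonds, both rings, C5, C8 and C10, and the chloroalkene with its geometry (the allene substituent facing the diene ends up next to C8). On step economy and on direct control of the alkene geometry this plan is the stronger one.
- Against it: A1 needs a tetrasubstituted chloroallene of one axial configuration next to an ortho-methoxyaryl ring, a motif that can ionise to a propargyl/allenyl cation and so racemise or shift chlorine. The dienophile is an unactivated, fully substituted allene bond that must build the quaternary C10, which calls for temperatures at which that racemisation is likely. A four-atom tether gives little bias between trans and cis fusion, and the absolute configuration depends on the diene choosing the chlorine face over the aryl face. The C6=C7 bond of A2 must then be reduced without touching the chloroalkene.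
- Comparison: the chosen strategy gives up this brevity. In return each stereochemical element is set by a separate step of known course: C5 from 5, C10 by a suprafacial shift, C8 and the alkene geometry by one hydride addition.

**Alternative 2:** The disconnection cuts C8–C9 and C7–C8, taking C8 and its methyl group out of ring B, which leaves the trans-hydrindanone A3 and diazoethane A4. Forward, a Lewis acid would promote addition of A4 to the C9 carbonyl of A3 and migration of C7 with loss of nitrogen, giving the decalone A5.
- For it: A3 is small, the less substituted C7 should migrate rather than the quaternary C10, and ring B is enlarged and methylated in one step. For ring construction alone it is about as short as the chosen closure.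
- Against it: A5 still lacks C11, chlorine and the arene. These would have to be attached at the C9 carbonyl, the most hindered carbon of the skeleton, by an addition or olefination that forms a tetrasubstituted alkene between a quaternary and a tertiary centre. The C8 configuration from the migration is uncontrolled and would be lost on enolisation, so it must be set again. A3 needs its own asymmetric synthesis, and A4 is hazardous.
- Comparison: this plan puts the hard bond (C9–C11) after ring closure. The chosen strategy joins C9, C11 and the arene before ring B exists, so C9 is never attacked intermolecularly.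

**Alternative 3:** The disconnection cuts the arene bonds C5′–C6′, C1′–C2′ and C2′–C3′, leading back to the (E)-β-methoxyvinyl(methoxy)carbene complex of zerovalent chromium A6 and the terminal alkyne A7, a decalin whose C11 is a ketal carbon bearing the ethynyl group. Forward, a Dötz benzannulation would combine A6, A7 and one carbonyl ligand to the phenol A8.
- For it: the oxygen pattern is built regiospecifically (the substituted alkyne carbon ends up next to the new phenol), the C2′ hydroxyl arrives free and distinct from the C5′ ether, and the step is convergent. On differentiating the arene oxygens it is at least as good as the chosen route.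
- Against it: it solves the easy half of the molecule, since the arene of the chosen route comes from 1 in two steps. A7 already contains the whole congested C8=C9–C11 array, which must first be made by another method. The alkyne of A7 is neopentyl-like, β-alkoxyvinyl carbene complexes are prone to side reactions such as cyclopentannulation, and chromium is stoichiometric. Afterwards the C11 ketal of A8 must still be turned into the chloroalkene with C8 set, the same end game as from 16.
- Comparison: it is longer and moves no risk away from C9.

Key step: step 13

Remark on the chemistry: (S)-α-ionone (5) is taken to be purchasable as the single enantiomer; if only the racemate is at hand, it is resolved before step 3.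

## Route

**Step 1**
Reactants: 1 5-iodovanillin (4-hydroxy-3-iodo-5-methoxybenzaldehyde)
Product: 3 2-iodo-6-methoxybenzene-1,4-diol, via aryl formate 2 (not isolated)
Conditions: H2O2 (30 % aq), NaOH, H2O/THF, 0 °C → rt, N2; then dilute HCl
Reagents that add atoms: hydrogen peroxide, OO
Why: Dakin oxidation: the para-phenoxide drives aryl migration in the peroxide adduct of the aldehyde, and the formate 2 is saponified in the same alkaline medium; the aryl iodide is inert.

**Step 2**
Reactants: 3 2-iodo-6-methoxybenzene-1,4-diol
Product: 4 1-iodo-2,3,5-trimethoxybenzene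
Conditions: MeI, K2CO3, acetone, reflux, N2
Reagents that add atoms: iodomethane, CI
Why: Williamson O-methylation of both phenols; it is run directly on crude 3 under nitrogen because the hydroquinone is air-sensitive.

**Step 3**
Reactants: 5 (S)-α-ionone, (E)-4-[(1S)-2,6,6-trimethylcyclohex-2-en-1-yl]but-3-en-2-one
Product: 6 2-methyl-2-{(E)-2-[(1S)-2,6,6-trimethylcyclohex-2-en-1-yl]ethenyl}-1,3-dioxolane
Conditions: (Me3SiOCH2)2, Me3SiOTf (5 mol %), CH2Cl2, −78 °C
Reagents that add atoms: 1,2-bis(trimethylsilyloxy)ethane, C[Si](C)(C)OCCO[Si](C)(C)C
Why: Noyori ketalisation: silyl triflate catalysis at low temperature should form the dioxolane without moving the enone double bond, so the doubly allylic C5–H and with it the stereocentre stay untouched.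

**Step 4**
Reactants: 6 α-ionone dioxolane
Product: 7 (4S)-3,5,5-trimethyl-4-[(E)-2-(2-methyl-1,3-dioxolan-2-yl)ethenyl]cyclohex-2-en-1-one (ring enone, C2=O)
Conditions: Rh2(cap)4 (cap = caprolactamate, 1 mol %), t-BuOOH (70 % in H2O, 5 equiv), K2CO3 (0.5 equiv), CH2Cl2, rt
Reagents that add atoms: tert-butyl hydroperoxide, CC(C)(C)OO
Why: Radical allylic oxidation of the ring methylene C2, the only unhindered allylic CH2, to the enone; the C5 methine is shielded by the gem-dimethyl group and the C10 methyl and should react more slowly.

**Step 5**
Reactants: 7 ring enone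
Product: 8 (1S,4S)-3,5,5-trimethyl-4-[(E)-2-(2-methyl-1,3-dioxolan-2-yl)ethenyl]cyclohex-2-en-1-ol (C2–OH trans to the C5 side chain)
Conditions: KBH(s-Bu)3 (1.2 equiv), THF, −78 °C; H2O
Reagents that add atoms: none
Why: 1,2-reduction of a β,β-disubstituted cyclohexenone by a bulky borohydride; in the sofa conformer with the C5 side chain pseudoaxial, the axial C4 methyl blocks the opposite face, so hydride should arrive on the side of the chain and set C2 with OH trans to it.

**Step 6**
Reactants: 8 trans allylic alcohol
Product: 9 tributyl(stannyl)methyl ether of 8, tributyl({[(1S,4S)-3,5,5-trimethyl-4-[(E)-2-(2-methyl-1,3-dioxolan-2-yl)ethenyl]cyclohex-2-en-1-yl]oxy}methyl)stannane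
Conditions: KH, THF, 0 °C; Bu3SnCH2I, 0 °C → rt
Reagents that add atoms: tributyl(iodomethyl)stannane, CCCC[Sn](CCCC)(CCCC)CI
Why: Williamson etherification of the potassium alkoxide with the primary iodide; C2 is not touched.

**Step 7**
Reactants: 9 stannylmethyl ether
Product: 10 [(1S,6S)-1,5,5-trimethyl-6-[(E)-2-(2-methyl-1,3-dioxolan-2-yl)ethenyl]cyclohex-2-en-1-yl]methanol (quaternary C10: CH3 β, CH2OH on the face opposite the C5 chain; alkene now C1=C2)
Conditions: n-BuLi (1.5 equiv), THF, −78 → −20 °C; H2O
Reagents that add atoms: none
Why: Wittig–Still [2,3]-sigmatropic rearrangement: tin–lithium exchange gives the α-alkoxymethyllithium, which shifts suprafacially across C2–C1=C10, so the new carbon (future C9) bonds to C10 on the face that held the oxygen, anti to the C5 chain; the C2 carbinol thus sets the quaternary centre.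

**Step 8**
Reactants: 10 dienyl alcohol
Product: 11 [(1S,2S)-1,3,3-trimethyl-2-[2-(2-methyl-1,3-dioxolan-2-yl)ethyl]cyclohexyl]methanol
Conditions: H2 (1 atm), PtO2 (5 mol %), EtOAc, rt
Reagents that add atoms: none
Why: Heterogeneous hydrogenation of the two disubstituted alkenes (C1=C2 and C6=C7); platinum is chosen to limit hydrogenolysis of the allylic ketal, and no stereocentre is formed.

**Step 9**
Reactants: 11 saturated neopentyl alcohol
Product: 12 (1S,2S)-1,3,3-trimethyl-2-[2-(2-methyl-1,3-dioxolan-2-yl)ethyl]cyclohexane-1-carbaldehyde
Conditions: Dess–Martin periodinane, NaHCO3, CH2Cl2, 0 °C → rt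
Reagents that add atoms: none
Why: Dess–Martin oxidation of a primary alcohol; the aldehyde has no α-hydrogen and cannot epimerise, and the buffer protects the dioxolane.

**Step 10**
Reactants: 12 neopentyl aldehyde
Product: 13 2-{2-[(1S,2S)-2-ethynyl-2,6,6-trimethylcyclohexyl]ethyl}-2-methyl-1,3-dioxolane (terminal alkyne C9≡C11H on C10)
Conditions: MeC(O)C(N2)P(O)(OMe)2, K2CO3, MeOH, 0 °C → rt
Reagents that add atoms: dimethyl (1-diazo-2-oxopropyl)phosphonate, COP(=O)(OC)C(=[N+]=[N-])C(C)=O
Why: Ohira–Bestmann (Seyferth–Gilbert) homologation: the diazomethylphosphonate anion made in situ adds to the aldehyde, and elimination and 1,2-shift in the alkylidene carbene give the alkyne; a non-enolisable aldehyde suits the basic medium.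

**Step 11**
Reactants: 13 terminal alkyne; 4 1-iodo-2,3,5-trimethoxybenzene
Product: 14 2-methyl-2-{2-[(1S,2S)-2,6,6-trimethyl-2-[(2,3,5-trimethoxyphenyl)ethynyl]cyclohexyl]ethyl}-1,3-dioxolane
Conditions: PdCl2(PPh3)2 (3 mol %), CuI (5 mol %), Et3N/THF, rt → 40 °C
Reagents that add atoms: none
Why: Sonogashira coupling forms C11–C1′; the aryl iodide allows mild conditions despite the electron-rich, ortho-substituted ring.

**Step 12**
Reactants: 14 aryl alkyne dioxolane
Product: 15 4-{(1S,2S)-2,6,6-trimethyl-2-[(2,3,5-trimethoxyphenyl)ethynyl]cyclohexyl}butan-2-one (arylethynyl group on C10 trans to the 3-oxobutyl chain on C5)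
Conditions: 1 M HCl, THF, rt
Reagents that add atoms: water, O
Why: Acid-catalysed hydrolysis of the dioxolane; dilute acid at room temperature should not hydrate the internal aryl alkyne.

**Step 13**
Reactants: 15 alkynyl methyl ketone
Product: 16 (2,3,5-trimethoxyphenyl)[(4aS,8aS)-2,5,5,8a-tetramethyl-3,4,4a,5,6,7,8,8a-octahydronaphthalen-1-yl]methanone (C8=C9 enone, C11 ketone)
Conditions: FeCl3 (anhydrous, 20 mol %), ClCH2CH2Cl, rt → 60 °C
Reagents that add atoms: none
Why: FeCl3 binds the C8 carbonyl oxygen, the alkyne carbon C9 attacks C8, and positive charge develops on C11, where the aryl ring (with its 2′-methoxy donor) stabilises it. The alkoxide closes onto C11 to an oxetene, and four-electron ring opening gives the C8=C9 bond and the C11 ketone, a formal [2+2] cycloaddition–cycloreversion. The closest known reaction type is the Lewis- or Brønsted-acid-catalysed intramolecular alkyne–carbonyl metathesis of aryl alkynes tethered to ketones, which gives 2-aroylcycloalkenes. Ring B closes in a 6-exo-dig mode with respect to the alkyne, since only C9 enters the ring. No stereocentre is formed; C5 and C10 are carried through unchanged. The step needs regioselectivity: bonding through C11 would give a seven-membered ring and an unstabilised vinyl cation at C9, so ring size and cation stability both favour C8–C9 with oxygen on C11. It also needs the ketone, not the 2′-methoxy oxygen or chloride, to engage the alkyne; the trans-diequatorial alkynyl and oxobutyl groups on ring A and the quaternary C10 hold C8 close to C9, and the catalytic amount of FeCl3 limits chloride capture and demethylative benzofuran formation.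

**Step 14**
Reactants: 16 aryl enone
Product: 17 (E)-trimethylsilyl enol ether: C9=C11 with OSiMe3 (side of C8) and the 2,3,5-trimethoxyphenyl ring (side of C10) on C11; C8 bears H α and CH3 β
Conditions: [(Ph3P)CuH]6 (0.5 equiv), Me3SiCl (3 equiv), THF, rt
Reagents that add atoms: chlorotrimethylsilane, C[Si](C)(C)Cl
Why: Copper hydride conjugate reduction with silyl trapping (Stryker reduction): hydride should add to C8 from the α face, opposite the axial C10 methyl, through the s-cis enone, which sets the 8β-methyl centre and places the oxygen syn to C8 in a tetrasubstituted enol ether that cannot isomerise.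

**Step 15**
Reactants: 17 silyl enol ether
Product: 19 (E)-enol triflate: as 17 with OSO2CF3 in place of OSiMe3, via lithium enolate 18 (not isolated)
Conditions: MeLi, THF, 0 °C; then PhNTf2, −78 °C → rt
Reagents that add atoms: N-phenylbis(trifluoromethanesulfonimide), O=S(=O)(N(c1ccccc1)S(=O)(=O)C(F)(F)F)C(F)(F)F; methyllithium, [Li]C (lithium of 18 only)
Why: Silicon–lithium exchange frees the lithium enolate with its geometry intact (a fully substituted enolate has no pathway for equilibration), and O-sulfonylation with the triflimide gives the enol triflate.

**Step 16**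
Reactants: 19 enol triflate
Product: 20 trimethyl ether of the target: (E)-chloroalkene C9=C11 with Cl syn to C8 and the 2,3,5-trimethoxyphenyl ring on C11
Conditions: Ni(cod)2 (15 mol %), LiCl (3 equiv), DMA/THF, rt
Reagents that add atoms: lithium chloride, [Li+].[Cl-]
Why: Nickel-catalysed triflate–halide exchange of an enol triflate: oxidative addition of zerovalent nickel into C11–O, exchange of triflate for chloride and C–Cl reductive elimination, with the alkene geometry expected to be retained.

**Step 17**
Reactants: 20 trimethyl ether
Product: 21 2-{(E)-chloro[(2S,4aS,8aS)-2,5,5,8a-tetramethyloctahydronaphthalen-1(2H)-ylidene]methyl}-6-methoxycyclohexa-2,5-diene-1,4-dione (methoxy-p-quinone)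
Conditions: (NH4)2Ce(NO3)6 (2.5 equiv), MeCN/H2O, 0 °C
Reagents that add atoms: water, O
Why: Oxidative demethylation of the para-dimethoxy pair (C2′, C5′) by tetravalent cerium gives the p-quinone, with the 3′-methoxy group kept as a vinylogous ester; the electron-poor, twisted chloroalkene should not be oxidised.

**Step 18**
Reactants: 21 quinone
Product: 22 target, 2-{(E)-chloro[(2S,4aS,8aS)-2,5,5,8a-tetramethyloctahydronaphthalen-1(2H)-ylidene]methyl}-6-methoxybenzene-1,4-diol
Conditions: Na2S2O4, EtOAc/H2O, rt, N2
Reagents that add atoms: none
Why: Two-electron reduction of the quinone to the hydroquinone by dithionite; nothing else in the molecule is reducible under these conditions.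

## Compound list

1 | 5-iodovanillin (4-hydroxy-3-iodo-5-methoxybenzaldehyde) | COc1cc(C=O)cc(I)c1O | starting material
2 | 4-hydroxy-3-iodo-5-methoxyphenyl formate | COc1cc(OC=O)cc(I)c1O | intermediate
3 | 2-iodo-6-methoxybenzene-1,4-diol | COc1cc(O)cc(I)c1O | intermediate
4 | 1-iodo-2,3,5-trimethoxybenzene | COc1cc(OC)cc(I)c1OC | intermediate
5 | (S)-α-ionone | CC1=CCCC(C)(C)[C@@H]1/C=C/C(C)=O | starting material
6 | 2-methyl-2-{(E)-2-[(1S)-2,6,6-trimethylcyclohex-2-en-1-yl]ethenyl}-1,3-dioxolane | CC1=CCCC(C)(C)[C@@H]1/C=C/C2(C)OCCO2 | intermediate
7 | (4S)-3,5,5-trimethyl-4-[(E)-2-(2-methyl-1,3-dioxolan-2-yl)ethenyl]cyclohex-2-en-1-one | CC1=CC(=O)CC(C)(C)[C@@H]1/C=C/C2(C)OCCO2 | intermediate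
8 | (1S,4S)-3,5,5-trimethyl-4-[(E)-2-(2-methyl-1,3-dioxolan-2-yl)ethenyl]cyclohex-2-en-1-ol (trans) | CC1=C[C@@H](O)CC(C)(C)[C@@H]1/C=C/C2(C)OCCO2 | intermediate
9 | tributyl(stannyl)methyl ether of 8 | CC1=C[C@@H](OC[Sn](CCCC)(CCCC)CCCC)CC(C)(C)[C@@H]1/C=C/C2(C)OCCO2 | intermediate
10 | [(1S,6S)-1,5,5-trimethyl-6-[(E)-2-(2-methyl-1,3-dioxolan-2-yl)ethenyl]cyclohex-2-en-1-yl]methanol | C[C@]1(CO)C=CCC(C)(C)[C@@H]1/C=C/C2(C)OCCO2 | intermediate
11 | [(1S,2S)-1,3,3-trimethyl-2-[2-(2-methyl-1,3-dioxolan-2-yl)ethyl]cyclohexyl]methanol | C[C@]1(CO)CCCC(C)(C)[C@@H]1CCC2(C)OCCO2 | intermediate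
12 | (1S,2S)-1,3,3-trimethyl-2-[2-(2-methyl-1,3-dioxolan-2-yl)ethyl]cyclohexane-1-carbaldehyde | C[C@]1(C=O)CCCC(C)(C)[C@@H]1CCC2(C)OCCO2 | intermediate
13 | 2-{2-[(1S,2S)-2-ethynyl-2,6,6-trimethylcyclohexyl]ethyl}-2-methyl-1,3-dioxolane | C[C@]1(C#C)CCCC(C)(C)[C@@H]1CCC2(C)OCCO2 | intermediate
14 | 2-methyl-2-{2-[(1S,2S)-2,6,6-trimethyl-2-[(2,3,5-trimethoxyphenyl)ethynyl]cyclohexyl]ethyl}-1,3-dioxolane | COc1cc(OC)cc(C#C[C@@]2(C)CCCC(C)(C)[C@@H]2CCC3(C)OCCO3)c1OC | intermediate
15 | 4-{(1S,2S)-2,6,6-trimethyl-2-[(2,3,5-trimethoxyphenyl)ethynyl]cyclohexyl}butan-2-one | COc1cc(OC)cc(C#C[C@@]2(C)CCCC(C)(C)[C@@H]2CCC(C)=O)c1OC | intermediate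
16 | (2,3,5-trimethoxyphenyl)[(4aS,8aS)-2,5,5,8a-tetramethyl-3,4,4a,5,6,7,8,8a-octahydronaphthalen-1-yl]methanone | COc1cc(OC)cc(C(=O)C2=C(C)CC[C@H]3C(C)(C)CCC[C@]23C)c1OC | intermediate
17 | (E)-trimethylsilyl enol ether of the 8β-methyl aryl ketone (OSiMe3 syn to C8) | COc1cc(OC)cc(/C(O[Si](C)(C)C)=C2/[C@@H](C)CC[C@H]3C(C)(C)CCC[C@]23C)c1OC | intermediate
18 | lithium (E)-enolate corresponding to 17 | COc1cc(OC)cc(/C(O[Li])=C2/[C@@H](C)CC[C@H]3C(C)(C)CCC[C@]23C)c1OC | intermediate
19 | (E)-enol triflate (OSO2CF3 syn to C8) | COc1cc(OC)cc(/C(OS(=O)(=O)C(F)(F)F)=C2/[C@@H](C)CC[C@H]3C(C)(C)CCC[C@]23C)c1OC | intermediate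
20 | trimethyl ether of the target, (E)-chloroalkene | COc1cc(OC)cc(/C(Cl)=C2/[C@@H](C)CC[C@H]3C(C)(C)CCC[C@]23C)c1OC | intermediate
21 | methoxy-p-quinone of the target | COC1=CC(=O)C=C(/C(Cl)=C2/[C@@H](C)CC[C@H]3C(C)(C)CCC[C@]23C)C1=O | intermediate
22 | 2-{(E)-chloro[(2S,4aS,8aS)-2,5,5,8a-tetramethyloctahydronaphthalen-1(2H)-ylidene]methyl}-6-methoxybenzene-1,4-diol | COc1cc(O)cc(/C(Cl)=C2/[C@@H](C)CC[C@H]3C(C)(C)CCC[C@]23C)c1O | target

## Step count and least certain steps

Total: 18 steps. Longest linear sequence: 16 steps (steps 3–18, from 5). The arene branch (steps 1–2) joins at step 11.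

**Step 13 (key step).** The ketone may fail to engage the alkyne because C8–C9 bond formation next to the quaternary C10 is slow. Chloride capture of the vinyl cation, hydration of the alkyne by adventitious water, or attack of the 2′-methoxy oxygen on the activated alkyne with loss of its methyl group may then take over. Fallback: from 15, gold-catalysed hydration ((Ph3P)AuNTf2, wet dioxane) puts oxygen on the aryl-bearing C11 and gives the 1,5-diketone F1. Treating F1 with KOt-Bu in t-BuOH (intramolecular aldol condensation of the C9 enolate onto the C8 methyl ketone, then loss of water) comes back to the route at 16. The same bond is made stepwise by polar chemistry.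

**Step 14.** Hydride transfer to a tetrasubstituted β-carbon of an enone twisted out of conjugation may be slow, 1,2-reduction of the aryl ketone may compete, and facial selectivity may be poor if the aroyl group shields the α face. Fallback: from 16, hydrogen-atom-transfer reduction (Mn(dpm)3, dpm = dipivaloylmethanate, PhSiH3, i-PrOH), in which the hydrogen atom should reach C8 from the less hindered α face, gives the saturated ketone F2. Deprotonation of F2 at C9, its only enolisable position, with KN(SiMe3)2 and trapping with PhNTf2 returns to the route at 19. The enolate geometry then depends on allylic strain, and the geometric isomers may have to be separated.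

**Step 16.** Oxidative addition at the congested C11–O bond may be slow, the α-aryl alkenylnickel intermediate may lose its E/Z integrity, and reduction of the triflate may compete. Fallback: from 19, palladium-catalysed stannylation (Pd(PPh3)4, LiCl, Me3SnSnMe3, dioxane, heat) gives the alkenylstannane F3. Chlorodestannylation of F3 with CuCl2 in THF, which should proceed with retention, returns to the route at 20.

**Step 5.** Hydride delivery to the C2 carbonyl may show poor or reversed facial selectivity, because the two sofa conformers of the ring expose opposite faces. Fallback: from 7, reduction with NaBH4/CeCl3 (or isolation of the minor isomer) gives the cis alcohol F4. Mitsunobu inversion of F4 with 4-nitrobenzoic acid, PPh3 and diisopropyl azodicarboxylate gives the trans ester F5, and methanolysis (K2CO3, MeOH) returns to the route at 8.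

**Step 10.** Addition of the phosphonate anion to the neopentyl aldehyde, which is flanked by a quaternary and a tertiary carbon, may be too slow. Fallback: from 12, Corey–Fuchs olefination (CBr4, PPh3, Et3N, CH2Cl2) gives the dibromoalkene F6. Treating F6 with n-BuLi (2.2 equiv, THF, −78 °C) and water returns to the route at 13.

## Further compounds

F1 | step 13 | 1-(2,3,5-trimethoxyphenyl)-2-[(1R,2S)-1,3,3-trimethyl-2-(3-oxobutyl)cyclohexyl]ethan-1-one (1,5-diketone) | COc1cc(OC)cc(C(=O)C[C@@]2(C)CCCC(C)(C)[C@@H]2CCC(C)=O)c1OC
F2 | step 14 | saturated aryl ketone, 8β-methyl, 9β-aroyl trans-decalin | COc1cc(OC)cc(C(=O)[C@H]2[C@@H](C)CC[C@H]3C(C)(C)CCC[C@]23C)c1OC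
F3 | step 16 | (E)-alkenyl(trimethyl)stannane corresponding to 19 | COc1cc(OC)cc(/C([Sn](C)(C)C)=C2/[C@@H](C)CC[C@H]3C(C)(C)CCC[C@]23C)c1OC
F4 | step 5 | cis allylic alcohol, C2 epimer of 8 | CC1=C[C@H](O)CC(C)(C)[C@@H]1/C=C/C2(C)OCCO2
F5 | step 5 | 4-nitrobenzoate of 8 (trans) | CC1=C[C@@H](OC(=O)c2ccc(cc2)[N+](=O)[O-])CC(C)(C)[C@@H]1/C=C/C2(C)OCCO2
F6 | step 10 | 1,1-dibromoalkene from 12 | C[C@]1(C=C(Br)Br)CCCC(C)(C)[C@@H]1CCC2(C)OCCO2
A1 | alternative 1 | acyclic (E,E)-diene aryl chloroallene | C/C=C/C=C/C(C)(C)CCCC(C)=[C@@]=C(Cl)c1cc(OC)cc(OC)c1OC
A2 | alternative 1 | Diels–Alder adduct, trimethyl ether of the target with C6=C7 | COc1cc(OC)cc(/C(Cl)=C2/[C@@H](C)C=C[C@H]3C(C)(C)CCC[C@]23C)c1OC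
A3 | alternative 2 | trans-4,4,7a-trimethyloctahydro-1H-inden-1-one | O=C1CC[C@H]2C(C)(C)CCC[C@]12C
A4 | alternative 2 | diazoethane | CC=[N+]=[N-]
A5 | alternative 2 | 2,5,5,8a-tetramethyl trans-decalin-1-one (8α-methyl) | C[C@@H]1CC[C@H]2C(C)(C)CCC[C@]2(C)C1=O
A6 | alternative 3 | pentacarbonyl[(E)-1,3-dimethoxyprop-2-en-1-ylidene]chromium | CO/C=C/C(OC)=[Cr](=C=O)(=C=O)(=C=O)(=C=O)=C=O
A7 | alternative 3 | 2-ethynyl-2-[(4aS,8aS)-2,5,5,8a-tetramethyl-3,4,4a,5,6,7,8,8a-octahydronaphthalen-1-yl]-1,3-dioxolane | C#CC1(OCCO1)C2=C(C)CC[C@H]3C(C)(C)CCC[C@]23C
A8 | alternative 3 | 2-hydroxy-3,5-dimethoxyphenyl ketal on the decalin | COc1cc(OC)cc(C2(OCCO2)C3=C(C)CC[C@H]4C(C)(C)CCC[C@]34C)c1O
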